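The isoflavan is cut at C3–C4 and O1–C2. The phloroglucinol-type A ring, whose benzylic C4 and phenolic O1 sit ortho to each other, serves as a latent ortho-quinone methide, and C3 as the nucleophilic α-carbon of the B-ring arylacetyl unit. In one catalytic operation a chiral isothiourea-bound enolate, made from the 4-nitrophenyl ester of the MOM-protected, prenylated B-ring arylacetic acid, adds to the methide released from a MOM-protected 2-(tosylmethyl)phenol; the A-ring phenoxide then lactonises, closing the pyranone ring and setting C3 as (R). Lactone reduction, Mitsunobu closure of the pyran ring and removal of both MOM groups complete the synthesis.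

Key step: step 8

Assumption: aldehyde 1 is taken as a catalogue compound.
Assumption: the sense of induction follows the accepted model for isothiouronium (Z)-enolates (attack anti to the catalyst's C2 phenyl), by which the (2S,3R) catalyst should give (R) at C3; the antipodal catalyst is equally available should the sense prove opposite.
Remark: C3 is (R) in 17, 18, 19 and 20 alike, because the ranking oxygen-bearing carbon > B-ring carbon > C4 > H holds in all four.

Step 1
Reactants: 1 2,4-dihydroxy-6-methoxybenzaldehyde
Product: 2 2-hydroxy-6-methoxy-4-(methoxymethoxy)benzaldehyde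
Conditions: MOMCl (1.1 equiv), K2CO3, acetone, 0 °C to rt
Reagents that add atoms: chloromethyl methyl ether, COCCl
Why: Williamson-type O-alkylation should take only the 4-OH, because the 2-OH is held in a hydrogen bond to the aldehyde and is the poorer nucleophile.

Step 2
Reactants: 2 2-hydroxy-6-methoxy-4-(methoxymethoxy)benzaldehyde
Product: 4 3-methoxy-5-(methoxymethoxy)-2-[(4-methylphenyl)sulfonylmethyl]phenol, via salicyl alcohol 3 (not isolated)
Conditions: NaBH4, THF/MeOH, 0 °C; acetone quench; then TolSO2Na (3 equiv), AcOH/H2O, rt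
Reagents that add atoms: sodium p-toluenesulfinate, Cc1ccc(cc1)S(=O)[O-].[Na+]
Why: Borohydride reduction gives the labile salicyl alcohol, whose benzylic hydroxyl, flanked ortho and para by three oxygen donors, should ionise in weak acid (SN1-type substitution through the quinone-methide cation) and be captured at sulfur by sulfinate to give the storable sulfone, the hydride being destroyed first so that it cannot reduce the cation and the aryl MOM ether tolerating acetic acid at room temperature.

Step 3
Reactants: 5 3-methoxyphenol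
Product: 6 1-methoxy-3-(methoxymethoxy)benzene
Conditions: NaH, MOMCl, DMF, 0 °C to rt
Reagents that add atoms: chloromethyl methyl ether, COCCl
Why: Williamson etherification of the sodium phenoxide installs the MOM group that serves both as protecting group and as director for the two metalations.

Step 4
Reactants: 6 1-methoxy-3-(methoxymethoxy)benzene; 7 prenyl bromide (1-bromo-3-methylbut-2-ene)
Product: 9 1-methoxy-3-(methoxymethoxy)-2-(3-methylbut-2-en-1-yl)benzene, via C2-aryllithium 8 (not isolated)
Conditions: n-BuLi, THF, 0 °C to rt; CuI (10 mol%), 7, −78 °C to rt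
Reagents that add atoms: prenyl bromide (7), CC(C)=CCBr
Why: Directed ortho-metalation should occur at the C–H between the two oxygen directors, and copper-catalysed SN2 allylation with the primary allylic bromide should give the linear prenyl arene.

Step 5
Reactants: 9 1-methoxy-3-(methoxymethoxy)-2-(3-methylbut-2-en-1-yl)benzene; 10 ethylene oxide
Product: 12 2-[4-methoxy-2-(methoxymethoxy)-3-(3-methylbut-2-en-1-yl)phenyl]ethan-1-ol, via ortho-lithiated arene 11 (not isolated)
Conditions: s-BuLi, TMEDA, THF, −78 °C; 10 (THF solution), −78 °C to rt; aq. NH4Cl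
Reagents that add atoms: ethylene oxide (10), C1CO1
Why: With the position between the oxygens blocked, a second directed ortho-metalation should take place next to the stronger OMOM director under kinetic conditions (ring lithiation by complex-induced proximity outrunning deprotonation of the prenyl CH2), and the aryllithium opens the epoxide to the 2-arylethanol.

Step 6
Reactants: 12 2-[4-methoxy-2-(methoxymethoxy)-3-(3-methylbut-2-en-1-yl)phenyl]ethan-1-ol
Product: 14 [4-methoxy-2-(methoxymethoxy)-3-(3-methylbut-2-en-1-yl)phenyl]acetic acid, via arylacetaldehyde 13 (not isolated)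
Conditions: TEMPO (20 mol%), PhI(OAc)2 (2.2 equiv), MeCN/H2O (1:1), rt
Reagents that add atoms: water, O
Why: The TEMPO/oxoammonium oxidation (Epp–Widlanski conditions) takes the primary alcohol through the aldehyde hydrate to the acid without electrophilic halogen, so the prenyl alkene, the aryl ethers and the MOM group should survive.

Step 7
Reactants: 14 [4-methoxy-2-(methoxymethoxy)-3-(3-methylbut-2-en-1-yl)phenyl]acetic acid
Product: 15 4-nitrophenyl [4-methoxy-2-(methoxymethoxy)-3-(3-methylbut-2-en-1-yl)phenyl]acetate
Conditions: 4-nitrophenol, EDC·HCl, DMAP (5 mol%), CH2Cl2, 0 °C to rt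
Reagents that add atoms: 4-nitrophenol, Oc1ccc(cc1)[N+](=O)[O-]
Why: Steglich esterification gives an isolable activated ester, so the key step can run with a weak amine base alone and without acid chloride or anhydride by-products.

Step 8
Reactants: 4 3-methoxy-5-(methoxymethoxy)-2-[(4-methylphenyl)sulfonylmethyl]phenol; 15 4-nitrophenyl [4-methoxy-2-(methoxymethoxy)-3-(3-methylbut-2-en-1-yl)phenyl]acetate
Product: 17 (3R)-5-methoxy-7-(methoxymethoxy)-3-[4-methoxy-2-(methoxymethoxy)-3-(3-methylbut-2-en-1-yl)phenyl]-3,4-dihydro-2H-chromen-2-one, via o-quinone methide 16 (not isolated)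
Conditions: (2S,3R)-HyperBTM (10 mol%), iPr2NEt (2.5 equiv), CH2Cl2, 0 °C, 4 added slowly to 15 (1.2 equiv); rapid filtration through a short silica plug
Reagents that add atoms: none
Why: The amine base converts phenol 4 into its phenoxide, which expels p-toluenesulfinate to give o-quinone methide 16, while the isothiourea is N-acylated by ester 15 and the acyl isothiouronium is deprotonated (by released 4-nitrophenoxide or the amine) to the (Z)-ammonium enolate; the enolate carbon adds to the exocyclic methide carbon (C3–C4), the A ring rearomatises, and the new phenoxide attacks the acyl isothiouronium (O1–C2) and frees the catalyst. The closest known reaction type is the isothiourea- or carbene-catalysed Michael addition–lactonisation of C1-ammonium or azolium enolates with o-quinone methides generated in situ, which gives 3-substituted 3,4-dihydrocoumarins. The pyranone ring closes by 6-exo-trig acyl substitution at the catalyst-bound carbonyl. C3 is set by the catalyst: the enolate oxygen is held syn to sulfur by the 1,5-O···S contact, the pseudo-axial C2 phenyl group covers one face, and addition anti to it is expected to give (R). The step needs C–C bond formation at the methide carbon to outrun methide self-condensation and the reversible additions of sulfinate, aryloxide and catalyst, which the three oxygen donors ortho and para to C4 (fast, mild methide release), the slow addition of 4 and the small excess of 15 should secure. Because C3–H lies α to an aryl lactone, only a tertiary amine at 0 °C is used and 17 is filtered and reduced at once.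

Step 9
Reactants: 17 (3R)-5-methoxy-7-(methoxymethoxy)-3-[4-methoxy-2-(methoxymethoxy)-3-(3-methylbut-2-en-1-yl)phenyl]-3,4-dihydro-2H-chromen-2-one
Product: 18 2-{(2R)-3-hydroxy-2-[4-methoxy-2-(methoxymethoxy)-3-(3-methylbut-2-en-1-yl)phenyl]propyl}-3-methoxy-5-(methoxymethoxy)phenol
Conditions: LiAlH4, THF, −40 to 0 °C (17 added to the hydride); Rochelle salt work-up
Reagents that add atoms: none
Why: Hydride reduction of the aryl lactone should give the phenol and the primary alcohol, and inverse addition at low temperature keeps the transient α-aryl aldehyde short-lived so that C3 is not enolised.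

Step 10
Reactants: 18 2-{(2R)-3-hydroxy-2-[4-methoxy-2-(methoxymethoxy)-3-(3-methylbut-2-en-1-yl)phenyl]propyl}-3-methoxy-5-(methoxymethoxy)phenol
Product: 19 (3R)-5-methoxy-7-(methoxymethoxy)-3-[4-methoxy-2-(methoxymethoxy)-3-(3-methylbut-2-en-1-yl)phenyl]-3,4-dihydro-2H-chromene
Conditions: PPh3, DIAD, THF, 0 °C to rt
Reagents that add atoms: none
Why: In an intramolecular Mitsunobu etherification the only free phenol (O1) should displace the activated primary alcohol at C2 (6-exo-tet), with no bond to C3 made or broken.

Step 11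
Reactants: 19 (3R)-5-methoxy-7-(methoxymethoxy)-3-[4-methoxy-2-(methoxymethoxy)-3-(3-methylbut-2-en-1-yl)phenyl]-3,4-dihydro-2H-chromene
Product: 20 (3R)-3-[2-hydroxy-4-methoxy-3-(3-methylbut-2-en-1-yl)phenyl]-5-methoxy-3,4-dihydro-2H-chromen-7-ol
Conditions: aq. HCl (3 M)/MeOH, 40 °C, stopped at full conversion
Reagents that add atoms: none
Why: Acid-catalysed acetal exchange with methanol should remove both aryl MOM groups under conditions mild enough to leave the prenyl double bond and the C3 centre untouched.

Compound list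
1 | 2,4-dihydroxy-6-methoxybenzaldehyde | COc1cc(O)cc(O)c1C=O | starting material
2 | 2-hydroxy-6-methoxy-4-(methoxymethoxy)benzaldehyde | COCOc1cc(O)c(C=O)c(OC)c1 | intermediate
3 | 2-(hydroxymethyl)-3-methoxy-5-(methoxymethoxy)phenol (salicyl alcohol, not isolated) | COCOc1cc(O)c(CO)c(OC)c1 | intermediate
4 | 3-methoxy-5-(methoxymethoxy)-2-[(4-methylphenyl)sulfonylmethyl]phenol | COCOc1cc(O)c(CS(=O)(=O)c2ccc(C)cc2)c(OC)c1 | intermediate
5 | 3-methoxyphenol | COc1cccc(O)c1 | starting material
6 | 1-methoxy-3-(methoxymethoxy)benzene | COCOc1cccc(OC)c1 | intermediate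
7 | prenyl bromide (1-bromo-3-methylbut-2-ene) | CC(C)=CCBr | starting material
8 | [2-methoxy-6-(methoxymethoxy)phenyl]lithium (C2-aryllithium, not isolated) | [Li]c1c(OC)cccc1OCOC | intermediate
9 | 1-methoxy-3-(methoxymethoxy)-2-(3-methylbut-2-en-1-yl)benzene | COCOc1cccc(OC)c1CC=C(C)C | intermediate
10 | ethylene oxide (oxirane) | C1CO1 | starting material
11 | [4-methoxy-2-(methoxymethoxy)-3-(3-methylbut-2-en-1-yl)phenyl]lithium (ortho-lithiated arene, not isolated) | [Li]c1ccc(OC)c(CC=C(C)C)c1OCOC | intermediate
12 | 2-[4-methoxy-2-(methoxymethoxy)-3-(3-methylbut-2-en-1-yl)phenyl]ethan-1-ol | COCOc1c(CCO)ccc(OC)c1CC=C(C)C | intermediate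
13 | [4-methoxy-2-(methoxymethoxy)-3-(3-methylbut-2-en-1-yl)phenyl]acetaldehyde (not isolated) | COCOc1c(CC=O)ccc(OC)c1CC=C(C)C | intermediate
14 | [4-methoxy-2-(methoxymethoxy)-3-(3-methylbut-2-en-1-yl)phenyl]acetic acid | COCOc1c(CC(=O)O)ccc(OC)c1CC=C(C)C | intermediate
15 | 4-nitrophenyl [4-methoxy-2-(methoxymethoxy)-3-(3-methylbut-2-en-1-yl)phenyl]acetate | COCOc1c(CC(=O)Oc2ccc(cc2)[N+](=O)[O-])ccc(OC)c1CC=C(C)C | intermediate
16 | 5-methoxy-3-(methoxymethoxy)-6-methylidenecyclohexa-2,4-dien-1-one (o-quinone methide, not isolated) | C=C1C(=O)C=C(OCOC)C=C1OC | intermediate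
17 | (3R)-5-methoxy-7-(methoxymethoxy)-3-[4-methoxy-2-(methoxymethoxy)-3-(3-methylbut-2-en-1-yl)phenyl]-3,4-dihydro-2H-chromen-2-one | COc1cc(OCOC)cc2c1C[C@H](c1ccc(OC)c(CC=C(C)C)c1OCOC)C(=O)O2 | intermediate
18 | 2-{(2R)-3-hydroxy-2-[4-methoxy-2-(methoxymethoxy)-3-(3-methylbut-2-en-1-yl)phenyl]propyl}-3-methoxy-5-(methoxymethoxy)phenol | COc1cc(OCOC)cc(O)c1C[C@H](c1ccc(OC)c(CC=C(C)C)c1OCOC)CO | intermediate
19 | (3R)-5-methoxy-7-(methoxymethoxy)-3-[4-methoxy-2-(methoxymethoxy)-3-(3-methylbut-2-en-1-yl)phenyl]-3,4-dihydro-2H-chromene | COc1cc(OCOC)cc2c1C[C@H](c1ccc(OC)c(CC=C(C)C)c1OCOC)CO2 | intermediate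
20 | (3R)-3-[2-hydroxy-4-methoxy-3-(3-methylbut-2-en-1-yl)phenyl]-5-methoxy-3,4-dihydro-2H-chromen-7-ol | COc1cc(O)cc2c1C[C@H](c1ccc(OC)c(CC=C(C)C)c1O)CO2 | target

Total step count: 11 (A-ring branch 2, B-ring branch 5, key step 1, end game 3).
Longest linear sequence: 9 steps (steps 3–7, 8, 9–11).

Steps most likely to fail

Step 8. What may go wrong: self-condensation of the methide before the enolate reaches it, insufficient facial control by the catalyst, or erosion of C3 by enolisation of the aryl lactone under the basic conditions. The fallback is an auxiliary-controlled enolate alkylation that sets out from acid 14 and aldehyde 2 and rejoins the route at diol 18.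
- Acid 14 is converted through its pivalic mixed anhydride and lithiated (R)-4-benzyloxazolidin-2-one into (R)-4-benzyl-3-{[4-methoxy-2-(methoxymethoxy)-3-(3-methylbut-2-en-1-yl)phenyl]acetyl}-1,3-oxazolidin-2-one F1.
- Aldehyde 2 is O-allylated (allyl bromide, K2CO3, DMF) to 2-(allyloxy)-6-methoxy-4-(methoxymethoxy)benzaldehyde F2. This is reduced (NaBH4, MeOH) to [2-(allyloxy)-6-methoxy-4-(methoxymethoxy)phenyl]methanol F3 and brominated (PBr3, Et2O, −20 °C, used crude) to 2-(allyloxy)-6-methoxy-4-(methoxymethoxy)benzyl bromide F4.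
- The sodium (Z)-enolate of F1 (NaHMDS, THF, −78 °C) should be alkylated by F4 on the face remote from the auxiliary benzyl group. This would give (R)-4-benzyl-3-{(2R)-3-[2-(allyloxy)-6-methoxy-4-(methoxymethoxy)phenyl]-2-[4-methoxy-2-(methoxymethoxy)-3-(3-methylbut-2-en-1-yl)phenyl]propanoyl}-1,3-oxazolidin-2-one F5.
- LiBH4 (THF, MeOH) then releases the auxiliary and gives (2R)-3-[2-(allyloxy)-6-methoxy-4-(methoxymethoxy)phenyl]-2-[4-methoxy-2-(methoxymethoxy)-3-(3-methylbut-2-en-1-yl)phenyl]propan-1-ol F6.
- Pd(PPh3)4/morpholine removes the allyl ether to give 18, from which steps 10 and 11 follow unchanged.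

Step 5. What may go wrong: deprotonation of the doubly activated benzylic–allylic CH2 of the prenyl group instead of the ring C–H, or incomplete ring lithiation, either of which would scramble or destroy the side chain. The fallback brings the prenyl group in last, so that no organolithium base meets it; it sets out from phenol 5 and rejoins at alcohol 12.
- Magnesium-mediated ortho-formylation of 5 (MgCl2, Et3N, paraformaldehyde, MeCN, reflux) should give 2-hydroxy-4-methoxybenzaldehyde F7.
- MOM protection (MOMCl, iPr2NEt, CH2Cl2) gives 4-methoxy-2-(methoxymethoxy)benzaldehyde F8.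
- Wittig methylenation (Ph3PCH3Br, KOtBu, THF) gives 1-ethenyl-4-methoxy-2-(methoxymethoxy)benzene F9.
- Hydroboration–oxidation (9-BBN, THF; NaOH, H2O2) gives 2-[4-methoxy-2-(methoxymethoxy)phenyl]ethan-1-ol F10.
- The lithium alkoxide of F10 is lithiated between the two oxygens (n-BuLi, 2.2 equiv, THF, 0 °C) and prenylated (CuI, 7, −78 °C to rt) to give 12.

Step 11. What may go wrong: acid-catalysed addition of the freed 2′-phenol across the neighbouring prenyl double bond (closure to a 2,2-dimethylchroman), or hydration of that alkene, before both acetals have gone. The fallback replaces protic hydrolysis by a two-stage, aprotic exchange; it sets out from 19 and ends at 20.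
- TMSOTf/2,2′-bipyridyl (CH2Cl2, 0 °C) should convert both aryl MOM ethers into silyl ethers. This would give (3R)-5-methoxy-3-[4-methoxy-3-(3-methylbut-2-en-1-yl)-2-(trimethylsilyloxy)phenyl]-7-(trimethylsilyloxy)-3,4-dihydro-2H-chromene F11.
- F11 is then hydrolysed with water/MeOH at neutral pH to give 20.

Further compounds
F1 | step 8 | (R)-4-benzyl-3-{[4-methoxy-2-(methoxymethoxy)-3-(3-methylbut-2-en-1-yl)phenyl]acetyl}-1,3-oxazolidin-2-one | COCOc1c(CC(=O)N2C(=O)OC[C@H]2Cc2ccccc2)ccc(OC)c1CC=C(C)C
F2 | step 8 | 2-(allyloxy)-6-methoxy-4-(methoxymethoxy)benzaldehyde | C=CCOc1cc(OCOC)cc(OC)c1C=O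
F3 | step 8 | [2-(allyloxy)-6-methoxy-4-(methoxymethoxy)phenyl]methanol | C=CCOc1cc(OCOC)cc(OC)c1CO
F4 | step 8 | 2-(allyloxy)-6-methoxy-4-(methoxymethoxy)benzyl bromide | C=CCOc1cc(OCOC)cc(OC)c1CBr
F5 | step 8 | (R)-4-benzyl-3-{(2R)-3-[2-(allyloxy)-6-methoxy-4-(methoxymethoxy)phenyl]-2-[4-methoxy-2-(methoxymethoxy)-3-(3-methylbut-2-en-1-yl)phenyl]propanoyl}-1,3-oxazolidin-2-one | C=CCOc1cc(OCOC)cc(OC)c1C[C@H](c1ccc(OC)c(CC=C(C)C)c1OCOC)C(=O)N1C(=O)OC[C@H]1Cc1ccccc1
F6 | step 8 | (2R)-3-[2-(allyloxy)-6-methoxy-4-(methoxymethoxy)phenyl]-2-[4-methoxy-2-(methoxymethoxy)-3-(3-methylbut-2-en-1-yl)phenyl]propan-1-ol | C=CCOc1cc(OCOC)cc(OC)c1C[C@H](c1ccc(OC)c(CC=C(C)C)c1OCOC)CO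
F7 | step 5 | 2-hydroxy-4-methoxybenzaldehyde | COc1ccc(C=O)c(O)c1
F8 | step 5 | 4-methoxy-2-(methoxymethoxy)benzaldehyde | COCOc1cc(OC)ccc1C=O
F9 | step 5 | 1-ethenyl-4-methoxy-2-(methoxymethoxy)benzene | COCOc1cc(OC)ccc1C=C
F10 | step 5 | 2-[4-methoxy-2-(methoxymethoxy)phenyl]ethan-1-ol | COCOc1cc(OC)ccc1CCO
F11 | step 11 | (3R)-5-methoxy-3-[4-methoxy-3-(3-methylbut-2-en-1-yl)-2-(trimethylsilyloxy)phenyl]-7-(trimethylsilyloxy)-3,4-dihydro-2H-chromene | COc1cc(O[Si](C)(C)C)cc2c1C[C@H](c1ccc(OC)c(CC=C(C)C)c1O[Si](C)(C)C)CO2
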